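**Structural features**

The target is a diarylmethane: two fully substituted benzene rings joined only by one CH2 group. Ring A (C1 to C6) carries pentanoyl at C1, hydroxyls at C2, C4 and C6, methyl at C3 and the bridge at C5. Ring B (C1' to C6') carries the bridge at C1', hydroxyls at C2' and C4', butanoyl at C3', methyl at C5' and the only methyl ether at C6'. There is no stereocentre, so nothing has to be set or protected against epimerisation. The fragile parts are the electron-rich phenol rings (oxidation in base), the doubly benzylic bridge (acid or base can cut or scramble it once both rings are free phenols), and the C6' methyl ether, which is twisted between two ortho substituents and therefore exposed to Lewis acids. The real difficulty is that the rings are near twins, differing in one chain carbon and one O-methyl, so a symmetric union of two phloroglucinols through a one-carbon electrophile cannot distinguish them, and one oxygen out of six must be methylated on the right ring and the right side. The key step exploits the 1,3,5-oxygen pattern of ring B and the position of C6' between C1' and C5'. The chain C6'–C5'(CH3)–C4'(O)–C3'(H)–C2'(O) is the ring of a 3-methyl-4-alkoxy-2-pyranone (C6' is the lactone carbonyl, C2' is pyranone C6). C1' is the first side-chain carbon on pyranone C6 and already carries the ring A benzyl group, so forming C1'–C6' completes ring B with every substituent in place.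

**Logic of the disconnections**

21 to 20: the four benzyl–oxygen bonds (three on ring A, one on the C4' oxygen) are cut last. All temporary groups are of one kind, so a single neutral hydrogenolysis ends the synthesis without touching a carbon–carbon bond or the methyl ether. The gain is that ring A has no free hydroxyl in any earlier step, which suppresses bridge scrambling. The demand is that the aryl ketones and the diarylmethane survive H2 over Pd/C.

20 to 19: the O–CH3 bond at C6' is cut. In 19 the C2' hydroxyl is hydrogen-bonded to the butanoyl oxygen and the C4' oxygen is benzylated, so the C6' hydroxyl is the only free, acidic phenol. The gain is that the one permanent differentiating group is placed by the substrate, not by a reagent choice. The demand is mono-O-methylation without C-methylation.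

19 to 16 and 17: the C3'–acyl bond is cut. C3' is the only unsubstituted aromatic carbon in 16 and lies ortho or para to three oxygens, so no regiochemical question arises. The gain is that 16 is the direct product of the ring-forming step. The demand is an acylation mild enough for five aryl ethers and an acid-sensitive bridge.

16 to 14 (key disconnection): the C1'–C6' bond of ring B is cut, which turns ring B into a 2-pyranone with a two-carbon tether to ring A. The six ring B carbons are then already in order, the bridge CH2 becomes an ordinary chain carbon made by alkylation, and ring A enters complete. The demand is that an alkoxide opens the lactone and that the less acidic ketone enolate, the one bearing the ring A benzyl group, C-acylates the ester.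

14 to 5 and 13: the bond between the carbon alpha to pyranone C6 and the benzylic carbon of ring A is cut. It pairs the vinylogous acidity of the 6-methyl group with a benzylic electrophile and divides the molecule into two fragments of similar effort. The demand is clean deprotonation at the 6-methyl group and an electrophile whose ketone does not interfere.

13 to 12: carbon–bromine is traded for carbon–oxygen, because the bromide is too ionisable to carry further back. The demand is a neutral, cold bromination and immediate use.

12 to 11: the carbinol is traced to an aldehyde. The aldehyde is the group that electrophilic substitution can put on a fully oxygenated ring. The demand is reduction of the aldehyde beside an aryl ketone.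

11 to 10: the three benzyl–oxygen bonds on ring A are cut. Benzyl is chosen because it survives hydride, lithium amide, alkoxide and mild Lewis acid and leaves at the end without acid. The demand is O-alkylation, not C-alkylation, of three hydrogen-bonded phenols.

10 to 8: the C5–CHO bond is cut, and this carbon becomes the bridge. C5 is the only free ring position of 8. The demand is a formylation that tolerates free phenols.

8 to 6 and 7: the C1–acyl bond is cut. The two free positions of 6 are equivalent, so one acylation gives one product. The demand is to stop after one acyl group.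

5 to 4: the benzyl–oxygen bond on the pyranone C4 oxygen is cut. This oxygen ends as the free C4' hydroxyl, so it is protected with the same group as ring A. The demand is alkylation on the C4 oxygen, not on the carbonyl oxygen or C3.

4 to 3: the lactone O1–C2 bond is cut, giving an open 3,5-dioxo ester. The demand is lactonisation through the C5 enol oxygen.

3 to 1 and 2: the C4–C5 bond of the hexanoate is cut, giving a keto ester dianion and an acetyl donor. The demand is acylation at the terminal carbon without proton transfer from the product.

**Other disconnections considered**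

Alternative 1: Ring A would be built by a Danheiser benzannulation. The cuts are the C3–C4 and C1–C2 bonds (from a [2+2] union) and the C4–C5 bond (from a six-electron closure). Heating the 3-ethoxycyclobutenone A2, which carries the finished ring B benzyl group on C4, with the siloxyalkyne A3 would open A2 to a vinylketene, add A3, reopen the new cyclobutenone and close the dienylketene to phenol A1.
- In its favour: the cascade is thermal and neutral, and its regiochemistry follows from the polarity of the ynol ether.
- Against it here: A2 needs ring B finished first, including its methyl ether and butanoyl group, and made into a ketene partner although it carries an enolisable ketone. A3 is moisture-sensitive. After the cascade the ring A carbon still needs pentanoylation, and three different oxygen groups (silyl, ethyl, benzyl) must be removed. The ethyl ether calls for a boron halide in the presence of the twisted ring B methyl ether.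
- Comparison: on mechanism it is the equal of the chosen plan in taking regiochemistry from connectivity, and the better in avoiding alkoxide and any retro-Claisen risk. On structure it fits less well, because ring A of the target has three identical free hydroxyls and the differentiation it provides is wasted. On step economy it is the longer route.

Alternative 2: Both aryl–acyl bonds (C1–pentanoyl and C3'–butanoyl) would be cut and formed together. Irradiation of the pentaester A5 at 254 nm would move one pentanoyl and one butanoyl group from oxygen to the only free carbon of each ring, giving A4, and ester solvolysis would finish.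
- In its favour: no Lewis acid and no protecting group beyond the esters are needed. Each ring has one free carbon, so placement is unambiguous. Two bonds form in one operation.
- Against it here: the photo-Fries shift runs through radical pairs that can escape the cage. Two independent events must both succeed in one molecule. The product ketones absorb at the irradiation wavelength, and the doubly benzylic CH2 is a hydrogen donor. More seriously, the plan does not say how the acyl-free, unsymmetrical diarylmethane with one methyl ether on ring B is assembled; with no ketone present, chelation cannot direct the methylation.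
- Comparison: it is the better of the chosen plan in protecting-group economy and in avoiding acid at the acylation stage, and the equal in securing acyl regiochemistry by the substitution pattern. It is weaker in the expected efficiency of a twofold photoreaction and in leaving ring B assembly and O-methyl placement unsolved.

Alternative 3: Ring A would be built by an Effenberger annulation. The cuts are the C5–C6 and C2–C3 bonds. The silyl enol ether A7 would be acylated by malonyl dichloride A8 at both alpha carbons of its ketone, giving A6 as the trione tautomer of a methylphloroglucinol.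
- In its favour: two ring bonds form in one step from a three-carbon reagent, ring A appears as the free triol, and its one free carbon is exactly the pentanoyl position.
- Against it here: with an open-chain ketone, the second acylation usually goes through the enol oxygen and gives a 4-hydroxy-2-pyranone. Closure through carbon is dependable mainly where a ring forces it. The ring B butanoyl ketone is a second enolisable site, HCl is released beside benzyl ethers, and ring B with its methyl ether must again be complete beforehand.
- Comparison: on step economy for ring A it is the better of the chosen plan if the C,C-closure holds. On the later pentanoylation beside benzyl ethers it is the equal, since step 11 faces the same problem. On mechanism the two plans are related Claisen-type closures. In the chosen plan closure through oxygen only returns 14, whereas here it gives a hydroxypyranone whose anion resists reopening.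

Key step: step 10

Remarks on the chemistry:
- Remark 1: the pyranone oxygen that ends as the free C4' hydroxyl is carried as a benzyl ether instead of a methyl ether, and the alkoxide of the key step is matched to it. This is a change of protecting group only; the bond formed, the ring closed and the skeletons of 14 and 16 are unchanged. It removes the need to discriminate two ring B methyl ethers with a boron halide at the end.
- Remark 2: in the ring-opened ester the ester carbon and the keto arm are cis across C2=C3. Because the alkoxy group outranks the CH2 arm at C3, the correct descriptor is (2E); a (2Z) label would denote the isomer that cannot cyclise.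
- Remark 3: metal enolates and other anionic forms of a numbered compound are not numbered separately. Compounds 1 and 3 are racemic and configurationally labile; every other compound of the route is achiral.

Step 1
Reactants: 1 ethyl 2-methyl-3-oxobutanoate (ethyl 2-methylacetoacetate); 2 N-methoxy-N-methylacetamide
Product: 3 ethyl 2-methyl-3,5-dioxohexanoate (racemic)
Conditions: NaH, THF, 0 °C; n-BuLi, 0 °C; then 2, −78 → 0 °C; aq. HCl
Reagents that add atoms: none
Why: Acylation of a beta-keto ester dianion at its terminal carbon (Weiler dianion chemistry); the chelated tetrahedral adduct of the Weinreb amide persists until work-up, so the more acidic product cannot quench the dianion. The C2 stereocentre is racemic and disappears in step 2.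

Step 2
Reactants: 3 ethyl 2-methyl-3,5-dioxohexanoate
Product: 4 4-hydroxy-3,6-dimethyl-2H-pyran-2-one
Conditions: DBU, PhMe, reflux; aq. HCl
Reagents that add atoms: none
Why: Base-promoted lactonisation of a 3,5-dioxo ester: the C5 enol oxygen attacks the ester and ethanol is lost, the standard entry to 6-substituted 4-hydroxy-2-pyranones.

Step 3
Reactants: 4 4-hydroxy-3,6-dimethyl-2H-pyran-2-one
Product: 5 4-(benzyloxy)-3,6-dimethyl-2H-pyran-2-one
Conditions: BnOH, PPh3, DIAD, THF, 0 °C → rt
Reagents that add atoms: benzyl alcohol, OCc1ccccc1
Why: Mitsunobu etherification; the hydroxypyranone is a vinylogous carboxylic acid and is expected to be alkylated on the C4 oxygen, which avoids the carbonyl-oxygen and C3 alkylation that halide and carbonate can give.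

Step 4
Reactants: 6 2-methylbenzene-1,3,5-triol (2,4,6-trihydroxytoluene); 7 pentanoyl chloride
Product: 8 1-(2,4,6-trihydroxy-3-methylphenyl)pentan-1-one
Conditions: AlCl3, PhNO2–CH2Cl2, 0 → 50 °C; aq. HCl
Reagents that add atoms: none
Why: Friedel–Crafts acylation; the two free positions of 6 are equivalent by symmetry and the first acyl group deactivates the ring toward a second.

Step 5
Reactants: 8 1-(2,4,6-trihydroxy-3-methylphenyl)pentan-1-one
Product: 10 2,4,6-trihydroxy-3-methyl-5-pentanoylbenzaldehyde, via aryl iminium chloride 9 (not isolated)
Conditions: POCl3, DMF, EtOAc, 0 °C → rt; then H2O, 50 °C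
Reagents that add atoms: N,N-dimethylformamide, CN(C)C=O; water, O
Why: Vilsmeier–Haack formylation at the only free ring carbon, which is activated by three hydroxyls; water hydrolyses iminium salt 9 to the aldehyde.

Step 6
Reactants: 10 2,4,6-trihydroxy-3-methyl-5-pentanoylbenzaldehyde
Product: 11 2,4,6-tris(benzyloxy)-3-methyl-5-pentanoylbenzaldehyde
Conditions: BnBr, K2CO3, DMF, 60 °C
Reagents that add atoms: benzyl bromide, BrCc1ccccc1
Why: Williamson etherification in a dipolar aprotic solvent, where phenoxides alkylate on oxygen; excess halide and heat are used because all three hydroxyls are hydrogen-bonded to a carbonyl group.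

Step 7
Reactants: 11 2,4,6-tris(benzyloxy)-3-methyl-5-pentanoylbenzaldehyde
Product: 12 1-[2,4,6-tris(benzyloxy)-3-(hydroxymethyl)-5-methylphenyl]pentan-1-one
Conditions: NaBH4, THF–MeOH, −20 °C
Reagents that add atoms: none
Why: Chemoselective borohydride reduction; the aldehyde is far more electrophilic than the aryl ketone, which is twisted and shielded by two ortho benzyloxy groups.

Step 8
Reactants: 12 1-[2,4,6-tris(benzyloxy)-3-(hydroxymethyl)-5-methylphenyl]pentan-1-one
Product: 13 1-[2,4,6-tris(benzyloxy)-3-(bromomethyl)-5-methylphenyl]pentan-1-one
Conditions: PBr3, CH2Cl2, 0 °C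
Reagents that add atoms: phosphorus tribromide, BrP(Br)Br
Why: Conversion of a primary benzylic alcohol to the bromide through its phosphite ester. The bromide is ionisable because of the alkoxy-rich ring, so it is washed cold and used at once without chromatography.

Step 9
Reactants: 5 4-(benzyloxy)-3,6-dimethyl-2H-pyran-2-one; 13 1-[2,4,6-tris(benzyloxy)-3-(bromomethyl)-5-methylphenyl]pentan-1-one
Product: 14 4-(benzyloxy)-3-methyl-6-{2-[2,4,6-tris(benzyloxy)-3-methyl-5-pentanoylphenyl]ethyl}-2H-pyran-2-one
Conditions: LiN(iPr)2, THF, −78 °C; then 13, −78 → −30 °C
Reagents that add atoms: none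
Why: Vinylogous enolate alkylation: deprotonation of the 6-methyl group of a 4-alkoxy-2-pyranone gives an extended enolate that benzylic halides alkylate at the terminal carbon, and C3 is blocked by its methyl group. The pyranone anion is used in excess so the bromide is consumed before proton transfer from the pentanoyl chain or a second alkylation can compete.

Step 10
Reactants: 14 4-(benzyloxy)-3-methyl-6-{2-[2,4,6-tris(benzyloxy)-3-methyl-5-pentanoylphenyl]ethyl}-2H-pyran-2-one
Product: 16 1-{2,4,6-tris(benzyloxy)-3-[4-(benzyloxy)-2,6-dihydroxy-3-methylbenzyl]-5-methylphenyl}pentan-1-one, via ring-opened benzyl keto ester 15 (not isolated)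
Conditions: NaOCH2Ph (from NaH, BnOH), THF, 0 → 65 °C; aq. HCl
Reagents that add atoms: none
Why: Benzyloxide adds to the lactone carbonyl of 14 and the ring opens to the dienolate of ester 15, in which the enol ether double bond holds the ester and the keto arm cis (the 2E geometry). Proton exchange with benzyl alcohol gives a small share of the ketone enolate on the C6 side of 15 (chain locants), the carbon that bears the ring A benzyl group; this carbon attacks the ester carbonyl, benzyloxide leaves, and the cyclohexenedione tautomerises to the resorcinol, whose deprotonation makes the sequence irreversible. The closest known reaction type is the alkoxide-induced recyclisation of 4-alkoxy-6-alkyl-2-pyranones to phloroglucinol monoethers, a Claisen (Dieckmann-type) condensation modelled on polyketide folding. Ring B closes in the 6-(enolendo)-exo-trig mode. No stereocentre is formed. The selectivity needed is C-acylation through C6 only: O-acylation by the same enolate merely returns 14, the more acidic C4 enolate could close only a four-membered ring, and the pentanoyl enolate of ring A would have to close a twelve-membered ring. Because the alkoxide is the one already present in the enol ether and the ester, addition–elimination at C3 and transesterification are degenerate, and the benzyl ethers leave ring A without a phenoxide through which the bridge could be cut.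

Step 11
Reactants: 16 1-{2,4,6-tris(benzyloxy)-3-[4-(benzyloxy)-2,6-dihydroxy-3-methylbenzyl]-5-methylphenyl}pentan-1-one; 17 butanoic anhydride
Product: 19 1-{2,4,6-tris(benzyloxy)-3-[4-(benzyloxy)-3-butanoyl-2,6-dihydroxy-5-methylbenzyl]-5-methylphenyl}pentan-1-one, via difluoroboron chelate 18 (not isolated)
Conditions: BF3·OEt2, CH2Cl2, 0 °C → rt; then K2CO3, MeOH–H2O, rt
Reagents that add atoms: none
Why: Friedel–Crafts acylation (any aryl ester formed first can undergo Fries shift under the same Lewis acid) at C3', the only unsubstituted aromatic carbon in the molecule, ortho or para to three oxygens. BF3 is chosen because aryl benzyl ethers are expected to tolerate it at room temperature; the new ketone is held as chelate 18, and the basic methanolic work-up hydrolyses the chelate and any stray aryl butanoate.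

Step 12
Reactants: 19 1-{2,4,6-tris(benzyloxy)-3-[4-(benzyloxy)-3-butanoyl-2,6-dihydroxy-5-methylbenzyl]-5-methylphenyl}pentan-1-one
Product: 20 1-{2,4,6-tris(benzyloxy)-3-[4-(benzyloxy)-3-butanoyl-2-hydroxy-6-methoxy-5-methylbenzyl]-5-methylphenyl}pentan-1-one
Conditions: Me2SO4, K2CO3, acetone, rt
Reagents that add atoms: dimethyl sulfate, COS(=O)(=O)OC
Why: Chelation-controlled Williamson methylation: the C2' hydroxyl is tied to the butanoyl oxygen by a hydrogen bond, while the C6' hydroxyl, para to the ketone, is the most acidic and the only free one. Dimethyl sulfate with carbonate in acetone favours O- over C-methylation.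

Step 13
Reactants: 20 1-{2,4,6-tris(benzyloxy)-3-[4-(benzyloxy)-3-butanoyl-2-hydroxy-6-methoxy-5-methylbenzyl]-5-methylphenyl}pentan-1-one
Product: 21 1-{3-[(3-butanoyl-2,4-dihydroxy-6-methoxy-5-methylphenyl)methyl]-2,4,6-trihydroxy-5-methylphenyl}pentan-1-one (target)
Conditions: H2 (1 atm), Pd/C, EtOAc–MeOH, rt
Reagents that add atoms: none
Why: Hydrogenolysis of four aryl benzyl ethers under neutral conditions; ortho-hydroxyaryl ketones, the methyl ether and the diarylmethane are expected to be inert at ambient pressure and temperature, and the sensitive polyphenol is obtained by filtration and evaporation alone.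

**Compound list**

1 | ethyl 2-methyl-3-oxobutanoate (ethyl 2-methylacetoacetate; racemic, labile) | CCOC(=O)C(C)C(C)=O | starting material
2 | N-methoxy-N-methylacetamide | CC(=O)N(C)OC | starting material
3 | ethyl 2-methyl-3,5-dioxohexanoate (racemic, labile) | CCOC(=O)C(C)C(=O)CC(C)=O | intermediate
4 | 4-hydroxy-3,6-dimethyl-2H-pyran-2-one | CC1=CC(O)=C(C)C(=O)O1 | intermediate
5 | 4-(benzyloxy)-3,6-dimethyl-2H-pyran-2-one | CC1=CC(OCc2ccccc2)=C(C)C(=O)O1 | intermediate
6 | 2-methylbenzene-1,3,5-triol (2,4,6-trihydroxytoluene) | Cc1c(O)cc(O)cc1O | starting material
7 | pentanoyl chloride | CCCCC(=O)Cl | starting material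
8 | 1-(2,4,6-trihydroxy-3-methylphenyl)pentan-1-one | CCCCC(=O)c1c(O)cc(O)c(C)c1O | intermediate
9 | N-[(2,4,6-trihydroxy-3-methyl-5-pentanoylphenyl)methylidene]-N-methylmethanaminium chloride | CCCCC(=O)c1c(O)c(C)c(O)c(C=[N+](C)C)c1O.[Cl-] | intermediate (not isolated)
10 | 2,4,6-trihydroxy-3-methyl-5-pentanoylbenzaldehyde | CCCCC(=O)c1c(O)c(C)c(O)c(C=O)c1O | intermediate
11 | 2,4,6-tris(benzyloxy)-3-methyl-5-pentanoylbenzaldehyde | CCCCC(=O)c1c(OCc2ccccc2)c(C)c(OCc2ccccc2)c(C=O)c1OCc1ccccc1 | intermediate
12 | 1-[2,4,6-tris(benzyloxy)-3-(hydroxymethyl)-5-methylphenyl]pentan-1-one | CCCCC(=O)c1c(OCc2ccccc2)c(C)c(OCc2ccccc2)c(CO)c1OCc1ccccc1 | intermediate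
13 | 1-[2,4,6-tris(benzyloxy)-3-(bromomethyl)-5-methylphenyl]pentan-1-one | CCCCC(=O)c1c(OCc2ccccc2)c(C)c(OCc2ccccc2)c(CBr)c1OCc1ccccc1 | intermediate
14 | 4-(benzyloxy)-3-methyl-6-{2-[2,4,6-tris(benzyloxy)-3-methyl-5-pentanoylphenyl]ethyl}-2H-pyran-2-one | CCCCC(=O)c1c(OCc2ccccc2)c(C)c(OCc2ccccc2)c(CCC2=CC(OCc3ccccc3)=C(C)C(=O)O2)c1OCc1ccccc1 | intermediate
15 | benzyl (2E)-3-(benzyloxy)-2-methyl-5-oxo-7-[2,4,6-tris(benzyloxy)-3-methyl-5-pentanoylphenyl]hept-2-enoate | CCCCC(=O)c1c(OCc2ccccc2)c(C)c(OCc2ccccc2)c(CCC(=O)C/C(OCc2ccccc2)=C(/C)C(=O)OCc2ccccc2)c1OCc1ccccc1 | intermediate (not isolated)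
16 | 1-{2,4,6-tris(benzyloxy)-3-[4-(benzyloxy)-2,6-dihydroxy-3-methylbenzyl]-5-methylphenyl}pentan-1-one | CCCCC(=O)c1c(OCc2ccccc2)c(C)c(OCc2ccccc2)c(Cc2c(O)cc(OCc3ccccc3)c(C)c2O)c1OCc1ccccc1 | intermediate
17 | butanoic anhydride | CCCC(=O)OC(=O)CCC | starting material
18 | difluoroboron chelate of 19 (BF2 bridges the C2' phenolate oxygen and the butanoyl oxygen) | CCCC1=[O+][B-](F)(F)Oc2c1c(OCc1ccccc1)c(C)c(O)c2Cc1c(OCc2ccccc2)c(C)c(OCc2ccccc2)c(C(=O)CCCC)c1OCc1ccccc1 | intermediate (not isolated)
19 | 1-{2,4,6-tris(benzyloxy)-3-[4-(benzyloxy)-3-butanoyl-2,6-dihydroxy-5-methylbenzyl]-5-methylphenyl}pentan-1-one | CCCCC(=O)c1c(OCc2ccccc2)c(C)c(OCc2ccccc2)c(Cc2c(O)c(C(=O)CCC)c(OCc3ccccc3)c(C)c2O)c1OCc1ccccc1 | intermediate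
20 | 1-{2,4,6-tris(benzyloxy)-3-[4-(benzyloxy)-3-butanoyl-2-hydroxy-6-methoxy-5-methylbenzyl]-5-methylphenyl}pentan-1-one | CCCCC(=O)c1c(OCc2ccccc2)c(C)c(OCc2ccccc2)c(Cc2c(O)c(C(=O)CCC)c(OCc3ccccc3)c(C)c2OC)c1OCc1ccccc1 | intermediate
21 | 1-{3-[(3-butanoyl-2,4-dihydroxy-6-methoxy-5-methylphenyl)methyl]-2,4,6-trihydroxy-5-methylphenyl}pentan-1-one | CCCCC(=O)c1c(O)c(C)c(O)c(Cc2c(O)c(C(=O)CCC)c(O)c(C)c2OC)c1O | target

**Step count and least certain steps**

Total: 13 steps. Longest linear sequence: 10 steps (steps 4 to 13, from 6 to 21). The pyranone branch (steps 1 to 3) joins at step 9.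

Step 10 (key step). The most likely failure is stalling at the ring-opened stage: the resting species is the conjugated dienolate of 15, and the enolate needed for closure is the less acidic one, so the system may merely shuttle between 14 and 15. On long heating, alkoxide may instead attack the ketone of 15 and cut the chain by retro-Claisen cleavage. Fallback, from 14 back to 16: open the lactone briefly with NaOCH2Ph at 0 °C, quench with acetic acid and isolate 15; no compound outside the list is made (F0). Then add 15 to an excess of LiN(iPr)2 in THF at −78 °C and warm. This forms the dianion (conjugated dienolate plus the kinetic C6 enolate), the known way to force Claisen closure of polycarbonyl esters without a nucleophilic alkoxide present, and gives 16 after acidification.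

Step 9. The benzylic bromide 13 may ionise and self-condense before it meets the nucleophile, and proton transfer from the pentanoyl alpha-CH2 to the pyranone anion or a second alkylation may lower the conversion. Fallback, from 5 and 11 back to 14, bypassing 12 and 13: add the lithium enolate of 5 (LiN(iPr)2, THF, −78 °C) to aldehyde 11 to give 4-(benzyloxy)-6-{2-hydroxy-2-[2,4,6-tris(benzyloxy)-3-methyl-5-pentanoylphenyl]ethyl}-3-methyl-2H-pyran-2-one F1 (racemic). Then remove the benzylic hydroxyl by ionic hydrogenation (Et3SiH, CF3CO2H, CH2Cl2, −20 °C); the trialkoxybenzyl cation is well stabilised and takes up hydride to give 14.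

Step 11. Three processes threaten it: Lewis-acid loss of benzyl groups (most likely the C4' ether once the neighbouring ketone binds boron), acid-induced scission of the bridge by ipso attack on ring B, and acylation of the pentanoyl alpha-carbon. Fallback, from 16 back to 19: Houben–Hoesch reaction with butanenitrile (ZnCl2, HCl gas, Et2O, 0 °C). The nitrile does not acylate oxygen or ketone alpha-carbons and needs no oxophilic boron acid. The product separates as 1-{6-(benzyloxy)-2,4-dihydroxy-5-methyl-3-[2,4,6-tris(benzyloxy)-3-methyl-5-pentanoylbenzyl]phenyl}butan-1-iminium chloride F2, which warm water hydrolyses to 19.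

Step 6. Etherification may stop short at the hydrogen-bonded hydroxyls, or the fully substituted ring may be benzylated on carbon with loss of aromaticity. Fallback, from 8 back to 11, which reverses the order of protection and formylation: benzylate 8 (BnBr, K2CO3, DMF, 60 °C), a routine operation on trihydroxyaryl ketones, to give 1-[2,4,6-tris(benzyloxy)-3-methylphenyl]pentan-1-one F3. Then formylate the one free ring carbon under Vilsmeier–Haack conditions (POCl3, DMF, 60 °C; aq. NaOAc) to reach 11.

Step 12. Methylation may spread to the hydrogen-bonded C2' hydroxyl or occur on a ring B carbon. Fallback, from 19 directly to 21, skipping 20 and step 13: methylate both hydroxyls (excess Me2SO4, K2CO3, DMF) to 1-{2,4,6-tris(benzyloxy)-3-[4-(benzyloxy)-3-butanoyl-2,6-dimethoxy-5-methylbenzyl]-5-methylphenyl}pentan-1-one F4. Then treat with BCl3 (CH2Cl2, −78 → 0 °C), which removes the methyl ether ortho to the butanoyl group through carbonyl assistance together with the four benzyl ethers. The temperature must be kept low to spare the twisted C6' methyl ether.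

**Further compounds**

F0 | step 10 | none | none
F1 | step 9 | 4-(benzyloxy)-6-{2-hydroxy-2-[2,4,6-tris(benzyloxy)-3-methyl-5-pentanoylphenyl]ethyl}-3-methyl-2H-pyran-2-one (racemic) | CCCCC(=O)c1c(OCc2ccccc2)c(C)c(OCc2ccccc2)c(C(O)CC2=CC(OCc3ccccc3)=C(C)C(=O)O2)c1OCc1ccccc1
F2 | step 11 | 1-{6-(benzyloxy)-2,4-dihydroxy-5-methyl-3-[2,4,6-tris(benzyloxy)-3-methyl-5-pentanoylbenzyl]phenyl}butan-1-iminium chloride | CCCCC(=O)c1c(OCc2ccccc2)c(C)c(OCc2ccccc2)c(Cc2c(O)c(C(CCC)=[NH2+])c(OCc3ccccc3)c(C)c2O)c1OCc1ccccc1.[Cl-]
F3 | step 6 | 1-[2,4,6-tris(benzyloxy)-3-methylphenyl]pentan-1-one | CCCCC(=O)c1c(OCc2ccccc2)cc(OCc2ccccc2)c(C)c1OCc1ccccc1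
F4 | step 12 | 1-{2,4,6-tris(benzyloxy)-3-[4-(benzyloxy)-3-butanoyl-2,6-dimethoxy-5-methylbenzyl]-5-methylphenyl}pentan-1-one | CCCCC(=O)c1c(OCc2ccccc2)c(C)c(OCc2ccccc2)c(Cc2c(OC)c(C(=O)CCC)c(OCc3ccccc3)c(C)c2OC)c1OCc1ccccc1
A1 | alternative 1 | 1-{2,6-bis(benzyloxy)-3-[(6-ethoxy-2-hydroxy-3-methyl-4-{[tri(propan-2-yl)silyl]oxy}phenyl)methyl]-4-methoxy-5-methylphenyl}butan-1-one | CCOc1cc(O[Si](C(C)C)(C(C)C)C(C)C)c(C)c(O)c1Cc1c(OCc2ccccc2)c(C(=O)CCC)c(OCc2ccccc2)c(C)c1OC
A2 | alternative 1 | 4-{[2,4-bis(benzyloxy)-3-butanoyl-6-methoxy-5-methylphenyl]methyl}-3-ethoxycyclobut-2-en-1-one (racemic) | CCOC1=CC(=O)C1Cc1c(OCc2ccccc2)c(C(=O)CCC)c(OCc2ccccc2)c(C)c1OC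
A3 | alternative 1 | tri(propan-2-yl)(prop-1-yn-1-yloxy)silane | CC#CO[Si](C(C)C)(C(C)C)C(C)C
A4 | alternative 2 | target skeleton with pentanoate esters on the ring A oxygens at C4 and C6 and a butanoate ester on the ring B oxygen at C2' | CCCCC(=O)Oc1c(C)c(O)c(C(=O)CCCC)c(OC(=O)CCCC)c1Cc1c(OC(=O)CCC)c(C(=O)CCC)c(O)c(C)c1OC
A5 | alternative 2 | acyl-free diarylmethane pentaester: ring A as tripentanoate of its three hydroxyls, ring B as dibutanoate at the C2' and C4' oxygens with the C6' methyl ether | CCCCC(=O)Oc1cc(OC(=O)CCCC)c(Cc2c(OC(=O)CCC)cc(OC(=O)CCC)c(C)c2OC)c(OC(=O)CCCC)c1C
A6 | alternative 3 | 1-{2,6-bis(benzyloxy)-4-methoxy-5-methyl-3-[(2,4,6-trihydroxy-3-methylphenyl)methyl]phenyl}butan-1-one | Oc1cc(O)c(C)c(O)c1Cc1c(OCc2ccccc2)c(C(=O)CCC)c(OCc2ccccc2)c(C)c1OC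
A7 | alternative 3 | 1-{2,6-bis(benzyloxy)-4-methoxy-5-methyl-3-[3-(trimethylsilyloxy)pent-3-en-1-yl]phenyl}butan-1-one (either alkene geometry) | CC=C(CCc1c(OCc2ccccc2)c(C(=O)CCC)c(OCc2ccccc2)c(C)c1OC)O[Si](C)(C)C
A8 | alternative 3 | propanedioyl dichloride (malonyl dichloride) | O=C(Cl)CC(Cl)=O
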